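**Plan**

1. Locants follow germacranolide numbering: ring carbons C1–C10, C6 the lactone carbinol, C7 its neighbour, C11=C13 the methylene, C12 the lactone carbonyl, C14 the ester carbon, C15 the methyl. TBS = tert-butyldimethylsilyl.
2. Retrosynthesis: cut the C8 ester (epoxy acid side chain); then the C6–C7 bond together with the lactone O6–C12 bond, giving an open-chain ω-formyl 2-(bromomethyl)enoate; then C7–C11 (acrylate unit), C8–C9 (alkoxyallylboration), C1–C10 (Morita–Baylis–Hillman) and C1–C2 (alkyne formylation), back to (E)-3-methylpent-2-en-4-yn-1-ol.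
3. Forward: the chain grows from the C2–C6 epoxy alkyne to C1, then C10/C14/C9, then C8/C7, then C11–C13. The alkyne is semi-hydrogenated, the ten-membered carbocycle and the γ-lactone form together in one chromium-mediated operation, and the side chain is attached last.
4. Enabling feature: the C6–C7 bond is common to both rings and lies in the array O6–C6–C7–C11(=C13)–C12. This is the retron of an aldehyde plus a 2-(alkoxycarbonyl)allyl metal, so one C–C bond formation closes ring A (carbocycle) and ring B (lactone).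
5. Stereochemistry: C4/C5 and the side-chain epoxide come from Sharpless epoxidations (D- and L-tartrate); C8/C9 from a pinene-derived (Z)-γ-aryloxyallylborane; C10=C1 from SN2′ bromination of the Baylis–Hillman adduct; Z-C2=C3 from Lindlar reduction; C6/C7 from the cyclisation transition state.

Key step: step 20

**Step 1**
Reactants: 1 tiglic acid
Product: 2 (2E)-2-methylbut-2-en-1-ol
Conditions: LiAlH4, Et2O, 0 °C to rt; aqueous NaOH work-up
Reagents that add atoms: none
Why: LiAlH4 reduction of the carboxylic acid should give the allylic alcohol by 1,2-reduction without touching the trisubstituted E alkene.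

**Step 2**
Reactants: 2 (2E)-2-methylbut-2-en-1-ol
Product: 3 [(2S,3S)-2,3-dimethyloxiran-2-yl]methanol
Conditions: Ti(OiPr)4 (cat.), L-(+)-diisopropyl tartrate (cat.), t-BuOOH, 4 Å MS, CH2Cl2, −20 °C
Reagents that add atoms: tert-butyl hydroperoxide CC(C)(C)OO
Why: Sharpless asymmetric epoxidation, in which the L-(+)-tartrate titanium complex delivers oxygen to the face of the E allylic alcohol that gives the 2S,3S epoxide, setting both side-chain stereocentres.

**Step 3**
Reactants: 3 [(2S,3S)-2,3-dimethyloxiran-2-yl]methanol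
Product: 5 (2R,3S)-2,3-dimethyloxirane-2-carboxylic acid, via epoxy aldehyde 4 (not isolated)
Conditions: RuCl3 (cat.), NaIO4, CCl4–MeCN–H2O, rt
Reagents that add atoms: water O
Why: RuO4-type oxidation of the primary alcohol through the aldehyde hydrate should give the glycidic acid without touching the epoxide (the C2 descriptor changes only through priority).

**Step 4**
Reactants: 6 (2E)-3-methylpent-2-en-4-yn-1-ol
Product: 7 [(2R,3R)-3-ethynyl-3-methyloxiran-2-yl]methanol
Conditions: Ti(OiPr)4 (cat.), D-(−)-diisopropyl tartrate (cat.), t-BuOOH, 4 Å MS, CH2Cl2, −20 °C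
Reagents that add atoms: tert-butyl hydroperoxide CC(C)(C)OO
Why: Sharpless asymmetric epoxidation of the allylic alcohol (alkyne inert), in which the D-(−)-tartrate complex should give the 2R,3R epoxide that becomes C5 and C4 of the target.

**Step 5**
Reactants: 7 [(2R,3R)-3-ethynyl-3-methyloxiran-2-yl]methanol
Product: 8 tert-butyl{[(2R,3R)-3-ethynyl-3-methyloxiran-2-yl]methoxy}dimethylsilane
Conditions: TBSCl, imidazole, CH2Cl2, 0 °C to rt
Reagents that add atoms: tert-butyldimethylsilyl chloride CC(C)(C)[Si](C)(C)Cl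
Why: Standard silylation protects the C6 hydroxyl for the organolithium and oxidation steps that follow.

**Step 6**
Reactants: 8 tert-butyl{[(2R,3R)-3-ethynyl-3-methyloxiran-2-yl]methoxy}dimethylsilane
Product: 10 3-[(2R,3R)-3-(TBSO-methyl)-2-methyloxiran-2-yl]prop-2-ynal, via lithium acetylide 9 (not isolated)
Conditions: n-BuLi, THF, −78 °C; DMF, −78 to 0 °C; reverse quench into aq. KH2PO4
Reagents that add atoms: N,N-dimethylformamide CN(C)C=O
Why: Formylation of the lithium acetylide with DMF adds C1, and the buffered reverse quench should keep dimethylamine from adding to the ynal.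

**Step 7**
Reactants: 10 3-[(2R,3R)-3-(TBSO-methyl)-2-methyloxiran-2-yl]prop-2-ynal
Product: 11 methyl 2-{1-hydroxy-3-[(2R,3R)-3-(TBSO-methyl)-2-methyloxiran-2-yl]prop-2-yn-1-yl}prop-2-enoate (both carbinol epimers)
Conditions: methyl acrylate (excess), DABCO, 0 °C to rt
Reagents that add atoms: methyl acrylate C=CC(=O)OC
Why: Morita–Baylis–Hillman reaction with the highly electrophilic ynal should be fast; the new carbinol centre is formed unselectively and is removed in the next step.

**Step 8**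
Reactants: 11 Baylis–Hillman alcohol
Product: 12 methyl (2Z)-2-(bromomethyl)-5-[(2R,3R)-3-(TBSO-methyl)-2-methyloxiran-2-yl]pent-2-en-4-ynoate
Conditions: NBS, Me2S, CH2Cl2, 0 °C to rt
Reagents that add atoms: N-bromosuccinimide O=C1CCC(=O)N1Br
Why: Corey–Kim-type activation followed by SN2′ attack of bromide should give the rearranged primary bromide with the alkynyl group cis to CH2Br and the ester cis to H, which is the C10=C1 geometry of the target.

**Step 9**
Reactants: 12 (2Z)-allylic bromide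
Product: 13 methyl (2E)-2-formyl-5-[(2R,3R)-3-(TBSO-methyl)-2-methyloxiran-2-yl]pent-2-en-4-ynoate
Conditions: N-methylmorpholine N-oxide, 4 Å MS, MeCN, 0 °C to rt
Reagents that add atoms: N-methylmorpholine N-oxide C[N+]1([O-])CCOCC1
Why: Kornblum-type N-oxide oxidation (SN2 O-alkylation, then elimination) should give the aldehyde; the retained geometry, with the small formyl group cis to the alkynyl group, is also the thermodynamically preferred one.

**Step 10**
Reactants: 13 formyl enynoate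
Product: 14 methyl (2E)-2-[(1S,2S)-1-hydroxy-2-(4-methoxyphenoxy)but-3-en-1-yl]-5-[(2R,3R)-3-(TBSO-methyl)-2-methyloxiran-2-yl]pent-2-en-4-ynoate
Conditions: allyl 4-methoxyphenyl ether, s-BuLi, THF, −78 °C; (+)-Ipc2BOMe; BF3·OEt2; then 13, −78 °C; ethanolamine work-up
Reagents that add atoms: allyl 4-methoxyphenyl ether C=CCOc1ccc(OC)cc1
Why: Brown γ-alkoxyallylboration, in which the (Z)-γ-aryloxyallylborane adds 1,2 to the aldehyde through a chair transition state (8,9-syn) and the isopinocampheyl groups derived from (−)-α-pinene direct attack to the Re face, which should give the 8S,9S pair.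

**Step 11**
Reactants: 14 syn homoallylic alcohol
Product: 15 methyl (2E)-2-[(1S,2S)-1-acetoxy-2-(4-methoxyphenoxy)but-3-en-1-yl]-5-[(2R,3R)-3-(TBSO-methyl)-2-methyloxiran-2-yl]pent-2-en-4-ynoate
Conditions: Ac2O, pyridine, DMAP (cat.), CH2Cl2, 0 °C
Reagents that add atoms: acetic anhydride CC(=O)OC(C)=O
Why: Acetylation installs the C9 acetate of the target while O8 is still masked as the aryl ether, so no acyl migration is possible.

**Step 12**
Reactants: 15 acetate aryl ether
Product: 16 methyl (2E)-2-[(1S,2S)-1-acetoxy-2-hydroxybut-3-en-1-yl]-5-[(2R,3R)-3-(TBSO-methyl)-2-methyloxiran-2-yl]pent-2-en-4-ynoate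
Conditions: (NH4)2Ce(NO3)6, NaHCO3, MeCN–H2O, 0 °C
Reagents that add atoms: none
Why: Oxidative dearylation by tetravalent cerium (the electron-rich arene leaves as benzoquinone) should free O8–H at a stage where the epoxide is only propargylic and the enynoate is too electron-poor to be oxidised.

**Step 13**
Reactants: 16 C8 alcohol
Product: 17 methyl (2E)-2-[(1S,2S)-1-acetoxy-2-(TBSO)but-3-en-1-yl]-5-[(2R,3R)-3-(TBSO-methyl)-2-methyloxiran-2-yl]pent-2-en-4-ynoate
Conditions: TBSOTf, 2,6-lutidine, CH2Cl2, −78 to 0 °C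
Reagents that add atoms: tert-butyldimethylsilyl triflate CC(C)(C)[Si](C)(C)OS(=O)(=O)C(F)(F)F
Why: Silylation puts a fluoride-labile group that is a poor leaving group on O8, as the organochromium step requires.

**Step 14**
Reactants: 17 bis-silyl ether
Product: 19 methyl (2E)-2-[(1S,2R)-1-acetoxy-2-(TBSO)-3-oxopropyl]-5-[(2R,3R)-3-(TBSO-methyl)-2-methyloxiran-2-yl]pent-2-en-4-ynoate, via vicinal diol 18 (not isolated)
Conditions: OsO4 (cat.), NaIO4, 2,6-lutidine, dioxane–H2O, rt
Reagents that add atoms: osmium tetroxide O=[Os](=O)(=O)=O (oxygen donor, reoxidised by NaIO4 [Na+].[O-][I](=O)(=O)=O)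
Why: Johnson–Lemieux cleavage should take only the monosubstituted vinyl group, since the trisubstituted enoate conjugated with the alkyne is electron-poor, and it gives the C7 aldehyde.

**Step 15**
Reactants: 19 C7 aldehyde
Product: 20 methyl (2E)-2-[(1S,2S)-1-acetoxy-2-(TBSO)-3-hydroxy-4-(methoxycarbonyl)pent-4-en-1-yl]-5-[(2R,3R)-3-(TBSO-methyl)-2-methyloxiran-2-yl]pent-2-en-4-ynoate (both C7 epimers)
Conditions: methyl propiolate, i-Bu2AlH, N-methylmorpholine N-oxide, THF, 0 °C; then 19, 0 °C to rt; aq. KNaC4H4O6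
Reagents that add atoms: methyl propiolate C#CC(=O)OC
Why: Vinylalumination: 1,4-hydroalumination of the propiolate gives an α-(methoxycarbonyl)vinylalane that adds to the aldehyde without amine base, which the β-acetoxy aldehyde and the allylic acetate would not tolerate; the C7 carbinol is removed later.

**Step 16**
Reactants: 20 alkyne-stage bis-acrylate alcohol
Product: 21 methyl (2E,4Z)-2-[(1S,2S)-1-acetoxy-2-(TBSO)-3-hydroxy-4-(methoxycarbonyl)pent-4-en-1-yl]-5-[(2R,3R)-3-(TBSO-methyl)-2-methyloxiran-2-yl]penta-2,4-dienoate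
Conditions: H2 (1 atm), Pd/CaCO3 poisoned with Pb(OAc)2, quinoline, EtOAc, rt
Reagents that add atoms: none
Why: Lindlar semi-hydrogenation adds H2 syn to the alkyne, which reacts far faster than the hindered conjugated alkenes, and should give the Z C2=C3 bond.

**Step 17**
Reactants: 21 (2E,4Z)-dienoate
Product: 22 methyl (2E,4Z)-2-[(1S,2S)-1-acetoxy-2-(TBSO)-3-hydroxy-4-(methoxycarbonyl)pent-4-en-1-yl]-5-[(2R,3R)-3-(hydroxymethyl)-2-methyloxiran-2-yl]penta-2,4-dienoate
Conditions: TBAF, AcOH, THF, 0 °C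
Reagents that add atoms: none
Why: Buffered fluoride should cleave the primary silyl ether much faster than the hindered secondary one, and the acetic acid buffer suppresses acetate migration and Payne rearrangement of the epoxy alcohol.

**Step 18**
Reactants: 22 diol
Product: 23 methyl (2E,4Z)-2-[(1S,2S)-1-acetoxy-2-(TBSO)-3-hydroxy-4-(methoxycarbonyl)pent-4-en-1-yl]-5-[(2R,3S)-3-formyl-2-methyloxiran-2-yl]penta-2,4-dienoate
Conditions: TEMPO (cat.), PhI(OAc)2, CH2Cl2–pH 7 buffer, rt
Reagents that add atoms: none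
Why: Oxoammonium (TEMPO) oxidation is selective for the primary alcohol over the hindered, electron-poor secondary allylic alcohol, and near-neutral conditions should preserve the vinyl epoxide and the epoxy aldehyde.

**Step 19**
Reactants: 23 hydroxy aldehyde
Product: 24 methyl (2E,4Z)-2-[(1S,2S,3Z)-1-acetoxy-5-bromo-2-(TBSO)-4-(methoxycarbonyl)pent-3-en-1-yl]-5-[(2R,3S)-3-formyl-2-methyloxiran-2-yl]penta-2,4-dienoate
Conditions: NBS, Me2S, CH2Cl2, 0 °C
Reagents that add atoms: N-bromosuccinimide O=C1CCC(=O)N1Br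
Why: SN2′ bromination of the Baylis–Hillman-type alcohol, as in step 8, should give the (Z)-2-(bromomethyl)enoate while the aldehyde stays untouched.

**Step 20**
Reactants: 24 ω-formyl allylic bromide
Product: 27 ten-membered lactone with O8–TBS and O9–acetyl (target skeleton with the silyl ether in place of the C8 ester), via allylchromium species 25 (not isolated), via ring-closed chromium alkoxide 26 (not isolated)
Conditions: CrCl2 (excess), THF, rt, slow addition of 24, high dilution
Reagents that add atoms: none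
Why: Two equivalents of CrCl2 (divalent chromium, one electron each) convert the allylic C13–Br bond into a σ-allylchromium species of trivalent chromium, whose γ-carbon C7 adds to the C6 formyl group through a closed six-membered chair transition state with allylic transposition (new C6–C7 bond, C11=C13 methylene), after which the C6 chromium alkoxide acylates on the C12 methyl ester. The closest known reaction type is the intramolecular Nozaki–Hiyama–Kishi (Barbier-type) 2-(alkoxycarbonyl)allylation of ω-formyl allylic bromides used to close trans-fused ten-membered α-methylene-γ-lactones, 4,5-epoxy-6-aldehydes included. The carbocycle closes by a 10-exo-trig addition to the aldehyde and the lactone by a 5-exo-trig acyl substitution with loss of methoxide. C6 and C7 are created together: their anti relation (trans-fused lactone) should come from the chair in which the C5 and C8 branches are both equatorial, open to the Z bromide because the σ-allylchromium isomers interconvert by 1,3-metal shift, while the sense of C7 is set by C8 (C8–H eclipsing the allyl plane to avoid allylic 1,3-strain, new bond anti to the C8–C9 donor bond, silyloxy group outside) and that of C6 follows from the chair and from the preset C4/C5 epoxide held in the same forming ring. The step needs this one diastereomer out of four and needs chromium to react only at the C–Br bond; the short all-cis C10=C1–C2=C3 tether, which spans only the diequatorial chair, and the two preset stereo-pairs are relied on for the first, and the mild reducing power of CrCl2 (inert to epoxy aldehyde, vinyl epoxide, dienoate and allylic acetate) together with the non-leaving silyloxy group on C8 for the second. High dilution keeps the reaction intramolecular.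

**Step 21**
Reactants: 27 silyl-protected lactone
Product: 28 8-hydroxy lactone (target lacking the C8 acyl group)
Conditions: TBAF, AcOH, THF, 0 °C to rt
Reagents that add atoms: none
Why: Buffered fluoride desilylation avoids acid (vinyl epoxide) and free alkoxide (acetate migration, translactonisation) and should free O8–H.

**Step 22**
Reactants: 28 8-hydroxy lactone; 5 (2R,3S)-2,3-dimethyloxirane-2-carboxylic acid
Product: 30 target CNP0229507.5, via mixed anhydride 29 (not isolated)
Conditions: 5, 2,4,6-trichlorobenzoyl chloride, Et3N, THF, rt; then 28, DMAP, toluene, rt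
Reagents that add atoms: none
Why: Yamaguchi esterification through the mixed anhydride and the acylpyridinium should acylate the hindered secondary O8–H with the α,α-disubstituted epoxy acid without touching any stereocentre.

**Compound list**

1 | tiglic acid, (2E)-2-methylbut-2-enoic acid | C/C=C(\C)C(=O)O | starting material
2 | (2E)-2-methylbut-2-en-1-ol | C/C=C(\C)CO | intermediate
3 | [(2S,3S)-2,3-dimethyloxiran-2-yl]methanol | C[C@@H]1O[C@@]1(C)CO | intermediate
4 | (2R,3S)-2,3-dimethyloxirane-2-carbaldehyde | C[C@@H]1O[C@@]1(C)C=O | intermediate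
5 | (2R,3S)-2,3-dimethyloxirane-2-carboxylic acid | C[C@@H]1O[C@@]1(C)C(=O)O | intermediate
6 | (2E)-3-methylpent-2-en-4-yn-1-ol | C#C/C(C)=C/CO | starting material
7 | [(2R,3R)-3-ethynyl-3-methyloxiran-2-yl]methanol | C#C[C@@]1(C)O[C@@H]1CO | intermediate
8 | tert-butyl{[(2R,3R)-3-ethynyl-3-methyloxiran-2-yl]methoxy}dimethylsilane | C#C[C@@]1(C)O[C@@H]1CO[Si](C)(C)C(C)(C)C | intermediate
9 | lithium acetylide of 8 | [Li]C#C[C@@]1(C)O[C@@H]1CO[Si](C)(C)C(C)(C)C | intermediate
10 | 3-[(2R,3R)-3-(TBSO-methyl)-2-methyloxiran-2-yl]prop-2-ynal | O=CC#C[C@@]1(C)O[C@@H]1CO[Si](C)(C)C(C)(C)C | intermediate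
11 | methyl 2-{1-hydroxy-3-[(2R,3R)-3-(TBSO-methyl)-2-methyloxiran-2-yl]prop-2-yn-1-yl}prop-2-enoate (both carbinol epimers) | C=C(C(=O)OC)C(O)C#C[C@@]1(C)O[C@@H]1CO[Si](C)(C)C(C)(C)C | intermediate
12 | methyl (2Z)-2-(bromomethyl)-5-[(2R,3R)-3-(TBSO-methyl)-2-methyloxiran-2-yl]pent-2-en-4-ynoate | COC(=O)/C(CBr)=C/C#C[C@@]1(C)O[C@@H]1CO[Si](C)(C)C(C)(C)C | intermediate
13 | methyl (2E)-2-formyl-5-[(2R,3R)-3-(TBSO-methyl)-2-methyloxiran-2-yl]pent-2-en-4-ynoate | COC(=O)/C(C=O)=C/C#C[C@@]1(C)O[C@@H]1CO[Si](C)(C)C(C)(C)C | intermediate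
14 | methyl (2E)-2-[(1S,2S)-1-hydroxy-2-(4-methoxyphenoxy)but-3-en-1-yl]-5-[(2R,3R)-3-(TBSO-methyl)-2-methyloxiran-2-yl]pent-2-en-4-ynoate | COC(=O)/C(=C/C#C[C@@]1(C)O[C@@H]1CO[Si](C)(C)C(C)(C)C)[C@H](O)[C@@H](Oc1ccc(OC)cc1)C=C | intermediate
15 | methyl (2E)-2-[(1S,2S)-1-acetoxy-2-(4-methoxyphenoxy)but-3-en-1-yl]-5-[(2R,3R)-3-(TBSO-methyl)-2-methyloxiran-2-yl]pent-2-en-4-ynoate | COC(=O)/C(=C/C#C[C@@]1(C)O[C@@H]1CO[Si](C)(C)C(C)(C)C)[C@H](OC(C)=O)[C@@H](Oc1ccc(OC)cc1)C=C | intermediate
16 | methyl (2E)-2-[(1S,2S)-1-acetoxy-2-hydroxybut-3-en-1-yl]-5-[(2R,3R)-3-(TBSO-methyl)-2-methyloxiran-2-yl]pent-2-en-4-ynoate | COC(=O)/C(=C/C#C[C@@]1(C)O[C@@H]1CO[Si](C)(C)C(C)(C)C)[C@H](OC(C)=O)[C@@H](O)C=C | intermediate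
17 | methyl (2E)-2-[(1S,2S)-1-acetoxy-2-(TBSO)but-3-en-1-yl]-5-[(2R,3R)-3-(TBSO-methyl)-2-methyloxiran-2-yl]pent-2-en-4-ynoate | COC(=O)/C(=C/C#C[C@@]1(C)O[C@@H]1CO[Si](C)(C)C(C)(C)C)[C@H](OC(C)=O)[C@@H](O[Si](C)(C)C(C)(C)C)C=C | intermediate
18 | methyl (2E)-2-[(1S,2S)-1-acetoxy-2-(TBSO)-3,4-dihydroxybutyl]-5-[(2R,3R)-3-(TBSO-methyl)-2-methyloxiran-2-yl]pent-2-en-4-ynoate (both C7 epimers) | COC(=O)/C(=C/C#C[C@@]1(C)O[C@@H]1CO[Si](C)(C)C(C)(C)C)[C@H](OC(C)=O)[C@@H](O[Si](C)(C)C(C)(C)C)C(O)CO | intermediate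
19 | methyl (2E)-2-[(1S,2R)-1-acetoxy-2-(TBSO)-3-oxopropyl]-5-[(2R,3R)-3-(TBSO-methyl)-2-methyloxiran-2-yl]pent-2-en-4-ynoate | COC(=O)/C(=C/C#C[C@@]1(C)O[C@@H]1CO[Si](C)(C)C(C)(C)C)[C@H](OC(C)=O)[C@@H](O[Si](C)(C)C(C)(C)C)C=O | intermediate
20 | methyl (2E)-2-[(1S,2S)-1-acetoxy-2-(TBSO)-3-hydroxy-4-(methoxycarbonyl)pent-4-en-1-yl]-5-[(2R,3R)-3-(TBSO-methyl)-2-methyloxiran-2-yl]pent-2-en-4-ynoate (both C7 epimers) | COC(=O)/C(=C/C#C[C@@]1(C)O[C@@H]1CO[Si](C)(C)C(C)(C)C)[C@H](OC(C)=O)[C@@H](O[Si](C)(C)C(C)(C)C)C(O)C(=C)C(=O)OC | intermediate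
21 | methyl (2E,4Z)-2-[(1S,2S)-1-acetoxy-2-(TBSO)-3-hydroxy-4-(methoxycarbonyl)pent-4-en-1-yl]-5-[(2R,3R)-3-(TBSO-methyl)-2-methyloxiran-2-yl]penta-2,4-dienoate | COC(=O)/C(=C/C=C\[C@@]1(C)O[C@@H]1CO[Si](C)(C)C(C)(C)C)[C@H](OC(C)=O)[C@@H](O[Si](C)(C)C(C)(C)C)C(O)C(=C)C(=O)OC | intermediate
22 | methyl (2E,4Z)-2-[(1S,2S)-1-acetoxy-2-(TBSO)-3-hydroxy-4-(methoxycarbonyl)pent-4-en-1-yl]-5-[(2R,3R)-3-(hydroxymethyl)-2-methyloxiran-2-yl]penta-2,4-dienoate | COC(=O)/C(=C/C=C\[C@@]1(C)O[C@@H]1CO)[C@H](OC(C)=O)[C@@H](O[Si](C)(C)C(C)(C)C)C(O)C(=C)C(=O)OC | intermediate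
23 | methyl (2E,4Z)-2-[(1S,2S)-1-acetoxy-2-(TBSO)-3-hydroxy-4-(methoxycarbonyl)pent-4-en-1-yl]-5-[(2R,3S)-3-formyl-2-methyloxiran-2-yl]penta-2,4-dienoate | COC(=O)/C(=C/C=C\[C@@]1(C)O[C@@H]1C=O)[C@H](OC(C)=O)[C@@H](O[Si](C)(C)C(C)(C)C)C(O)C(=C)C(=O)OC | intermediate
24 | methyl (2E,4Z)-2-[(1S,2S,3Z)-1-acetoxy-5-bromo-2-(TBSO)-4-(methoxycarbonyl)pent-3-en-1-yl]-5-[(2R,3S)-3-formyl-2-methyloxiran-2-yl]penta-2,4-dienoate | COC(=O)/C(=C/C=C\[C@@]1(C)O[C@@H]1C=O)[C@H](OC(C)=O)[C@@H](O[Si](C)(C)C(C)(C)C)/C=C(\CBr)C(=O)OC | intermediate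
25 | σ-allylchromium dichloride from 24 (C13–CrCl2 in place of C13–Br) | COC(=O)/C(=C/C=C\[C@@]1(C)O[C@@H]1C=O)[C@H](OC(C)=O)[C@@H](O[Si](C)(C)C(C)(C)C)/C=C(\C[Cr](Cl)Cl)C(=O)OC | intermediate
26 | C6 chromium alkoxide of the ring-closed ten-membered hydroxy diester | Cl[Cr](Cl)O[C@H]1[C@H](C(=C)C(=O)OC)[C@H](O[Si](C)(C)C(C)(C)C)[C@@H](OC(C)=O)/C(C(=O)OC)=C\C=C/[C@@]2(C)O[C@H]12 | intermediate
27 | ten-membered 6,12-lactone with 4,5-epoxide, 14-methyl ester, 9-acetoxy and 8-OTBS (all stereocentres as in the target) | C=C1C(=O)O[C@H]2[C@H]1[C@H](O[Si](C)(C)C(C)(C)C)[C@@H](OC(C)=O)/C(C(=O)OC)=C\C=C/[C@@]1(C)O[C@H]21 | intermediate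
28 | 8-hydroxy lactone (27 without the silyl group) | C=C1C(=O)O[C@H]2[C@H]1[C@H](O)[C@@H](OC(C)=O)/C(C(=O)OC)=C\C=C/[C@@]1(C)O[C@H]21 | intermediate
29 | (2R,3S)-2,3-dimethyloxirane-2-carboxylic 2,4,6-trichlorobenzoic anhydride | C[C@@H]1O[C@@]1(C)C(=O)OC(=O)c1c(Cl)cc(Cl)cc1Cl | intermediate
30 | CNP0229507.5 (8-O-[(2R,3S)-2,3-dimethyloxirane-2-carbonyl] ester of 28) | C=C1C(=O)O[C@H]2[C@H]1[C@H](OC(=O)[C@]1(C)O[C@H]1C)[C@@H](OC(C)=O)/C(C(=O)OC)=C\C=C/[C@@]1(C)O[C@H]21 | target

**Step count**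

Total: 22 steps. Longest linear sequence: 19 steps (steps 4–22, from (2E)-3-methylpent-2-en-4-yn-1-ol); the side-chain acid takes 3 steps (steps 1–3).

**Steps most likely to fail**

1. Step 20 (ring closure). The ten-membered transition state may select the wrong pair of faces, giving the syn adduct (cis-fused lactone) or the anti adduct of opposite sense, because the open-chain Felkin–Anh preference of the epoxy aldehyde opposes the required 5,6-threo relation. In addition, the tertiary vinyl epoxide and the all-cis dienoate may ionise or isomerise under the Lewis-acidic trivalent chromium salts during the slow closure. The fallback closes the ring before the semi-hydrogenation, so that the chromium step meets a propargylic epoxide and a rigid enyne tether with a different conformational bias. It sets out from 20. Buffered TBAF removes the primary silyl group to give the alkyne-stage diol F1; TEMPO/PhI(OAc)2 gives the alkyne-stage hydroxy aldehyde F2; NBS/Me2S gives the alkyne-stage bromo aldehyde F3; CrCl2 under high dilution closes the ten-membered enyne lactone F4. Hydrogen over Pd/CaCO3 poisoned with Pb(OAc)2, with quinoline, then reduces the ring alkyne to the Z alkene, and the route is rejoined at 27.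

2. Step 10 (alkoxyallylboration). The doubly activated formyl enynoate may be consumed by conjugate addition or oligomerisation in the basic, Lewis-acidic borane mixture, or the pinene-derived reagent may discriminate poorly between the faces of this hindered conjugated aldehyde. The fallback forms the C9–C10 bond instead of C8–C9 and corrects the C9 configuration by inversion. It sets out from 10. Olefination with Ph3P=C(I)CO2Me gives the (2Z)-α-iodo enynoate F5. A NiCl2-catalysed CrCl2 coupling (Nozaki–Hiyama–Kishi) with the α-silyloxy aldehyde F6 should give, under Felkin–Anh control, the 8,9-anti alcohol F7. A Mitsunobu reaction with acetic acid (PPh3, DIAD) inverts C9 and installs the acetate, so the route is rejoined at 17 and steps 11–13 are not needed.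

3. Step 9 (oxidation of the bromide). The N-oxide may attack in the SN2′ sense at C1, which after elimination leads to a ketone, or the amine by-product may add to the product. The fallback replaces halide oxidation by allylic transposition of an acetate followed by alcohol oxidation. It sets out from 11. Ac2O/DMAP gives the secondary acetate F8; catalytic DABCO in THF isomerises it to the primary (2E)-allylic acetate F9; K2CO3 in MeOH at 0 °C gives the allylic alcohol F10; MnO2 in CH2Cl2 oxidises it to 13.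

**Further compounds**

F1 | step 20 | methyl (2E)-2-[(1S,2S)-1-acetoxy-2-(TBSO)-3-hydroxy-4-(methoxycarbonyl)pent-4-en-1-yl]-5-[(2R,3R)-3-(hydroxymethyl)-2-methyloxiran-2-yl]pent-2-en-4-ynoate | COC(=O)/C(=C/C#C[C@@]1(C)O[C@@H]1CO)[C@H](OC(C)=O)[C@@H](O[Si](C)(C)C(C)(C)C)C(O)C(=C)C(=O)OC
F2 | step 20 | methyl (2E)-2-[(1S,2S)-1-acetoxy-2-(TBSO)-3-hydroxy-4-(methoxycarbonyl)pent-4-en-1-yl]-5-[(2R,3S)-3-formyl-2-methyloxiran-2-yl]pent-2-en-4-ynoate | COC(=O)/C(=C/C#C[C@@]1(C)O[C@@H]1C=O)[C@H](OC(C)=O)[C@@H](O[Si](C)(C)C(C)(C)C)C(O)C(=C)C(=O)OC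
F3 | step 20 | methyl (2E)-2-[(1S,2S,3Z)-1-acetoxy-5-bromo-2-(TBSO)-4-(methoxycarbonyl)pent-3-en-1-yl]-5-[(2R,3S)-3-formyl-2-methyloxiran-2-yl]pent-2-en-4-ynoate | COC(=O)/C(=C/C#C[C@@]1(C)O[C@@H]1C=O)[C@H](OC(C)=O)[C@@H](O[Si](C)(C)C(C)(C)C)/C=C(\CBr)C(=O)OC
F4 | step 20 | 2,3-didehydro analogue of 27 (ring alkyne C2≡C3) | C=C1C(=O)O[C@H]2[C@H]1[C@H](O[Si](C)(C)C(C)(C)C)[C@@H](OC(C)=O)/C(C(=O)OC)=C\C#C[C@@]1(C)O[C@H]21
F5 | step 10 | methyl (2Z)-2-iodo-5-[(2R,3R)-3-(TBSO-methyl)-2-methyloxiran-2-yl]pent-2-en-4-ynoate | COC(=O)/C(I)=C/C#C[C@@]1(C)O[C@@H]1CO[Si](C)(C)C(C)(C)C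
F6 | step 10 | (2S)-2-{[tert-butyl(dimethyl)silyl]oxy}but-3-enal | C=C[C@H](O[Si](C)(C)C(C)(C)C)C=O
F7 | step 10 | methyl (2E)-2-[(1R,2S)-1-hydroxy-2-(TBSO)but-3-en-1-yl]-5-[(2R,3R)-3-(TBSO-methyl)-2-methyloxiran-2-yl]pent-2-en-4-ynoate | COC(=O)/C(=C/C#C[C@@]1(C)O[C@@H]1CO[Si](C)(C)C(C)(C)C)[C@@H](O)[C@@H](O[Si](C)(C)C(C)(C)C)C=C
F8 | step 9 | methyl 2-{1-acetoxy-3-[(2R,3R)-3-(TBSO-methyl)-2-methyloxiran-2-yl]prop-2-yn-1-yl}prop-2-enoate | C=C(C(=O)OC)C(OC(C)=O)C#C[C@@]1(C)O[C@@H]1CO[Si](C)(C)C(C)(C)C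
F9 | step 9 | methyl (2E)-2-(acetoxymethyl)-5-[(2R,3R)-3-(TBSO-methyl)-2-methyloxiran-2-yl]pent-2-en-4-ynoate | COC(=O)/C(COC(C)=O)=C/C#C[C@@]1(C)O[C@@H]1CO[Si](C)(C)C(C)(C)C
F10 | step 9 | methyl (2E)-2-(hydroxymethyl)-5-[(2R,3R)-3-(TBSO-methyl)-2-methyloxiran-2-yl]pent-2-en-4-ynoate | COC(=O)/C(CO)=C/C#C[C@@]1(C)O[C@@H]1CO[Si](C)(C)C(C)(C)C
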